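## The problem

Target 34 is a C25 terpenoid built on a cis-fused 4,4,8,10-tetramethyl-Δ8-octalin (ring A = C1–C5 and C10, ring B = C5–C10). C9 carries a six-carbon chain (C11–C16) with a hydroxymethyl group on C13 and a furan-2(5H)-one joined through its C4 position to C16. The only stereocentres are the fusion carbons C5 (R) and C10 (S), with C5–H and C10–CH3 cis. No heteroatom sits near them, so each can be controlled only through the other or by an external chiral agent. The bond between them is the most congested in the molecule, joining quaternary C10 to a C5 that is flanked by quaternary C4. The tetrasubstituted C8=C9 double bond must be placed regiospecifically, because an acid-promoted drift to C7=C8 could not be undone. In the chain, C13=C14 is trisubstituted with CH2OH trans to C15, and C15=C16 is E; the remote ring stereocentres cannot relay either geometry, so both must come from stereospecific alkene constructions. The butenolide (acidic γ-hydrogens, Michael acceptor), the trienyl lactone chromophore and the allylic alcohol will not survive strong base, acid or hydride, so the lactone should be attached last under neutral conditions. What opens the structure is ring B itself: a cyclohexene with C8=C9 beside the fusion carbon C10 is the retron of a [4+2] cycloaddition between a C7=C8–C9=C10 diene and a C5=C6 dienophile linked through C1–C4, provided C6 temporarily carries an activating formyl group.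

## Retrosynthesis

**C16–C17 (34 ⇒ 31 + 33).** The last bond made is the one between the diene terminus and C4 of the butenolide. Cutting here, and not at C14–C15 or by an olefination across C15=C16, keeps the lactone out of every basic or reducing step. It also lets both alkene geometries be fixed beforehand, since a Stille coupling of dienyl iodide 31 with stannane 33 transfers them with retention. Iodide 31 lacks the sensitive chromophore, and 33 is one stannylation from commercial bromide 32. The coupling must run base-free at room temperature and tolerate the free C13 hydroxymethyl group.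

**C16–I and C12–C13 (31 ⇒ 30 ⇒ 23 + 26).** Iodide 31 is traced to vinylsilane 30, the silyl group being an inert placeholder for iodine. Silane 30 is cut at C12–C13 into bromide 23 and enynol 26 (from 24 and 25). Copper-catalysed trans-addition of Grignard reagent 27 across the propargylic triple bond of alkoxide 28 makes this bond and, through the chelated alkenylmagnesium 29, fixes the C13=C14 geometry in the same event. A cut at C11–C12 or a carbonyl olefination at C13=C14 would leave that geometry to be controlled separately. Bromide 23 carries only the bicyclic core and a primary halide. The forward reaction must add anti, at the alkyne carbon next to the CH2O group, and leave the E-vinylsilane alone.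

**Functional-group changes and the retron (23 ⇒ 22 ⇒ 21 ⇒ 20).** Bromide 23 comes from alcohol 22 and silyl ether 21. Ring B of 21 has no handle beyond its alkene, so a formyl group is added retrosynthetically at C6 to give aldehyde 20. This is the price of the Diels–Alder retron and is repaid by one decarbonylation. That step must excise the carbonyl carbon without moving C8=C9; the C6 centre itself is expendable.

**C5–C10 and C6–C7 (20 ⇒ 17).** Cutting both bonds of ring B that flank the C8=C9 alkene unravels the core to the acyclic, achiral trienal 17. Cutting ring A alone (C4–C5 or C5–C10) would leave a chiral cyclohexene with the quaternary C10 still to be made in enantioenriched form. The forward reaction has to deliver the cis fusion and one absolute sense. The first is built into 17 by placing the tether on the Z position of the diene terminus; the second is asked of a chiral amine catalyst acting on the enal. The stereochemical problem thereby moves to the geometry of one tetrasubstituted alkene.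

**Enal, diene and lactone (17 ⇒ 16 ⇒ 14 ⇒ 13 ⇒ 11 ⇒ 10 ⇒ 9).** The enal is cut at C5=C6 (Wittig) to aldehyde 16, and this to nitrile 14, which hides C5 at the aldehyde oxidation level through all organometallic steps. The terminal C7=C8 bond is cut next (methylenation of methyl ketone 13). Ketone 13 is the Weinreb product of amide 11, which comes from hydroxy amide 10 and finally from lactone 9, where C8 and C12 are tied together as a butyrolactone. An alkynoate carbometalation was considered for the same alkene but would put the ester carbon on C9 and force a later one-carbon homologation to reach C11–C12. The lactone already holds C8, C9, C11 and C12 at the right oxidation levels. Each forward step must leave the C9=C10 geometry untouched.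

**C1–C10 (9 ⇒ 7 + 4).** The tetrasubstituted alkene is cut at its sp2–sp3 bond into enol triflate 7 and the alkylborane 8 derived from alkene 4. A B-alkyl Suzuki coupling proceeds with retention, so the alkene geometry reduces to the geometry of an enol triflate. The fragments have five and seven carbons and no stereocentre.

**Fragments (7 ⇒ 5; 4 ⇒ 1 + 2).** Triflate 7 comes from commercial 2-acetylbutyrolactone 5 through its chelated enolate 6, which fixes the Z geometry. Nitrile 4 is the allylation product of isobutyronitrile 1 with allyl bromide 2 via anion 3, which installs the C4 gem-dimethyl group.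

## Roads not taken

**Alternative 1:** Hydrogen-atom-transfer radical closure of ring A.
- Cut: C4–C5.
- Forward step: Fe(acac)3 and PhSiH3 transfer a hydrogen atom to the 1,1-disubstituted alkene of cyclohexadienone A2. The tertiary C4 radical adds 6-exo to C5 of the less substituted enone arm and gives bicyclic enone A1.
- Merits: radical addition is forgiving of congestion, so the bond to quaternary C4 should form readily. The chain on C10 can reach C5 only from its own face, so the cis fusion is inherent.
- Weak points: the quaternary C10 of A2 must already be enantioenriched, in a dienone whose two arms differ only at C8/C9. A1 keeps a C7 carbonyl conjugated to C8=C9, which must be removed without reducing or shifting that alkene. The β,γ-unsaturated tert-butyl ester still has to be taken to the C12 alcohol.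
- Comparison: for making the hindered ring-A bond this road is the safer one, and its key reaction is known in kind. The chosen plan sets against it an achiral acyclic precursor, catalyst control of the absolute sense, both rings and both stereocentres in one step, and an activating group removed in a single step.

**Alternative 2:** Alkyne–alkynoate addition and lactonisation for the butenolide.
- Cut: C16–C17 and the lactone O–C bond.
- Forward step: Pd(OAc)2 with tris(2,6-dimethoxyphenyl)phosphine adds the terminal alkyne of enyne A4 across ethyl 4-hydroxybut-2-ynoate A5; the cis hydroxy ester then lactonises to alkynylbutenolide A3.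
- Merits: atom-economical, tin-free, mild, and the lactone ring is made from acyclic material.
- Weak points: A3 has C15≡C16 as an alkyne, which must be reduced to the E-alkene within a conjugated dienyne–butenolide. Cis-selective reduction gives the wrong geometry, and over-reduction or conjugate reduction of the lactone threatens. The step does nothing for the bicyclic core, which would still need its own solution, and A4 needs its trisubstituted alkene set separately.
- Comparison: in atom economy and avoidance of tin it is better than the Stille end-game chosen here. The chosen plan delivers E-C15=C16 directly from a geometry-defined iodide and spends its key step on the core, which is the harder problem.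

**Alternative 3:** Ireland–Claisen ring contraction.
- Cut: C5–C10, as in the chosen plan, but by a [3,3] shift.
- Forward step: the silyl ketene acetal of δ-lactone A7 rearranges, exchanging the lactone C–O bond for C5–C10 and giving cyclohexenecarboxylic acid A6.
- Merits: sigmatropic rearrangements form crowded bonds, quaternary centres included, reliably. Chirality is transferred from one carbinol centre that is easy to set, and no chiral catalyst is needed at the key step.
- Weak points: the ring contraction must go through a boat-like transition state with a trisubstituted alkene terminus, so the C5/C10 relationship depends on both the alkene geometry and that preference holding. Only ring A results. Ring B still requires reduction of the C6 carboxyl group, addition of C7 and C8 with its methyl group, closure of the tetrasubstituted C8=C9 alkene beside a quaternary centre, and selective saturation of C1=C2.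
- Comparison: as a way to make C5–C10 it is arguably surer than a cycloaddition. The chosen plan sets against it the closure of both rings and the regiospecific placement of C8=C9 in the same step, and a clearly shorter sequence.

Key step: step 10

Remark on the chemistry: the sense of induction in step 10 rests on the accepted face-shielding model for E-iminium ions of 5-benzylimidazolidinones, and the (2R,5R) catalyst is specified on that basis.

## Route

Step 1
Reactants: 1 isobutyronitrile; 2 allyl bromide
Product: 4 2,2-dimethylpent-4-enenitrile, via lithiated isobutyronitrile 3 (not isolated)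
Conditions: LiN(i-Pr)2, THF, −78 °C; then 2, −78 °C → rt
Reagents that add atoms: none
Why: Deprotonation gives the ketene-iminate 3, which is C-alkylated by allyl bromide (SN2 nitrile alkylation); this creates quaternary C4 with its two methyl groups and brings C1–C3 as a terminal alkene for hydroboration.

Step 2
Reactants: 5 2-acetylbutyrolactone
Product: 7 (1Z)-1-(2-oxooxolan-3-ylidene)ethyl trifluoromethanesulfonate, via chelated sodium enolate 6 (not isolated)
Conditions: NaH, Et2O, 0 °C; then Tf2O, −20 → 0 °C
Reagents that add atoms: trifluoromethanesulfonic anhydride, O=S(=O)(OS(=O)(=O)C(F)(F)F)C(F)(F)F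
Why: Enolate O-sulfonylation; in 6 sodium bridges the enolate oxygen and the lactone carbonyl oxygen, so triflation freezes the Z geometry (OTf cis to the future C8 carbonyl), which later places the tether cis to C8.

Step 3
Reactants: 4 2,2-dimethylpent-4-enenitrile; 7 (1Z)-1-(2-oxooxolan-3-ylidene)ethyl trifluoromethanesulfonate
Product: 9 2,2-dimethyl-6-[(3Z)-2-oxooxolan-3-ylidene]heptanenitrile, via B-alkyl-9-BBN borane 8 (not isolated)
Conditions: 4, 9-BBN-H, THF, 0 °C → rt; then 7, PdCl2(dppf) (5 mol%), AsPh3, aq. K3PO4, DMF, rt
Reagents that add atoms: none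
Why: 9-BBN adds anti-Markovnikov to the terminal alkene only, and the B-alkyl Suzuki–Miyaura coupling of 8 with the electron-poor enol triflate proceeds with retention at the sp2 carbon. This forms C1–C10 and the tetrasubstituted C9=C10 alkene with the chain cis to the lactone carbonyl.

Step 4
Reactants: 9 2,2-dimethyl-6-[(3Z)-2-oxooxolan-3-ylidene]heptanenitrile
Product: 10 (2Z)-7-cyano-2-(2-hydroxyethyl)-N-methoxy-N,3,7-trimethyloct-2-enamide
Conditions: MeNH(OMe)·HCl, AlMe3, CH2Cl2, 0 °C → rt; aq. potassium sodium tartrate
Reagents that add atoms: N,O-dimethylhydroxylamine hydrochloride, CNOC.Cl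
Why: Weinreb aminolysis; the aluminium amide opens the lactone at the acyl carbon, freeing C12–OH and turning C8 into an N-methoxy-N-methylamide. The tetrasubstituted alkene blocks conjugate addition and cannot change geometry, and the tertiary nitrile is inert at room temperature.

Step 5
Reactants: 10 (2Z)-7-cyano-2-(2-hydroxyethyl)-N-methoxy-N,3,7-trimethyloct-2-enamide
Product: 11 (2Z)-2-[2-(tert-butyldiphenylsilyloxy)ethyl]-7-cyano-N-methoxy-N,3,7-trimethyloct-2-enamide
Conditions: t-BuPh2SiCl, imidazole, CH2Cl2, 0 °C → rt
Reagents that add atoms: tert-butyl(chloro)diphenylsilane, CC(C)(C)[Si](Cl)(c1ccccc1)c1ccccc1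
Why: Standard silylation of the primary alcohol stops relactonisation; the tert-butyldiphenylsilyl group is chosen over smaller silyl groups because it must outlast the acidic amine salt of step 10.

Step 6
Reactants: 11 (2Z)-2-[2-(tert-butyldiphenylsilyloxy)ethyl]-7-cyano-N-methoxy-N,3,7-trimethyloct-2-enamide
Product: 13 (6Z)-7-acetyl-9-(tert-butyldiphenylsilyloxy)-2,2,6-trimethylnon-6-enenitrile, via magnesium hemiaminal chelate 12 (not isolated)
Conditions: MeMgBr, THF, −20 → 0 °C; aq. NH4Cl
Reagents that add atoms: methylmagnesium bromide, C[Mg]Br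
Why: Weinreb ketone synthesis; chelate 12 holds the tetrahedral adduct until work-up, so exactly one methyl group reaches C8, and the neopentyl-type nitrile does not react with MeMgBr at 0 °C.

Step 7
Reactants: 13 (6Z)-7-acetyl-9-(tert-butyldiphenylsilyloxy)-2,2,6-trimethylnon-6-enenitrile
Product: 14 (6Z)-7-[2-(tert-butyldiphenylsilyloxy)ethyl]-2,2,6,8-tetramethylnona-6,8-dienenitrile
Conditions: Ph3PCH3Br, KOt-Bu, THF, 0 °C; then 13, 0 °C → rt
Reagents that add atoms: methyltriphenylphosphonium bromide, C[P+](c1ccccc1)(c1ccccc1)c1ccccc1.[Br-]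
Why: Wittig methylenation of the methyl ketone installs C7 and completes the 2,3-disubstituted diene; carbonyl attack should outrun γ-deprotonation of the twisted enone, and the nitrile has no α-hydrogen.

Step 8
Reactants: 14 (6Z)-7-[2-(tert-butyldiphenylsilyloxy)ethyl]-2,2,6,8-tetramethylnona-6,8-dienenitrile
Product: 16 (6Z)-7-[2-(tert-butyldiphenylsilyloxy)ethyl]-2,2,6,8-tetramethylnona-6,8-dienal, via N-aluminio aldimine 15 (not isolated)
Conditions: i-Bu2AlH, CH2Cl2, −78 → −40 °C; aq. potassium sodium tartrate, then wet SiO2
Reagents that add atoms: water, O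
Why: i-Bu2AlH delivers one hydride to the nitrile and stops at aldimine 15, which mild hydrolysis converts into the C5 aldehyde; quaternary C4 excludes enolisation, and neither the silyl ether nor the diene is reducible.

Step 9
Reactants: 16 (6Z)-7-[2-(tert-butyldiphenylsilyloxy)ethyl]-2,2,6,8-tetramethylnona-6,8-dienal
Product: 17 (2E,8Z)-9-[2-(tert-butyldiphenylsilyloxy)ethyl]-4,4,8,10-tetramethylundeca-2,8,10-trienal
Conditions: Ph3P=CHCHO, toluene, 90 °C
Reagents that add atoms: (triphenylphosphoranylidene)acetaldehyde, O=CC=P(c1ccccc1)(c1ccccc1)c1ccccc1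
Why: Wittig reaction with the stabilised formylmethylene ylide gives the E-enal and adds C6 plus the temporary formyl carbon; 16 cannot self-condense because C4 is quaternary, and 90 °C lies well below the range of the [1,5]-hydrogen shift of the Z-diene.

Step 10
Reactants: 17 (2E,8Z)-9-[2-(tert-butyldiphenylsilyloxy)ethyl]-4,4,8,10-tetramethylundeca-2,8,10-trienal
Product: 20 (1R,4aS,8aR)-4-[2-(tert-butyldiphenylsilyloxy)ethyl]-3,4a,8,8-tetramethyl-1,2,4a,5,6,7,8,8a-octahydronaphthalene-1-carbaldehyde, via trienal iminium ion 18 (not isolated), via cycloadduct iminium ion 19 (not isolated)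
Conditions: (2R,5R)-5-benzyl-2-tert-butyl-3-methylimidazolidin-4-one·CF3CO2H (20 mol%), MeCN/H2O (98:2), −20 → 4 °C
Reagents that add atoms: none
Why: Proposed new method: condensation of the second-generation imidazolidinone salt with enal 17 gives the E-iminium ion 18, whose lowered LUMO should let the C5=C6 dienophile add to the tethered C7=C8–C9=C10 diene in a concerted but strongly asynchronous [4+2], with the bond from the iminium β-carbon C5 to the fully substituted terminus C10 leading and C6–C7 following, after which hydrolysis of 19 releases 20 and the amine; the closest known reaction type is the imidazolidinone-catalysed intramolecular Diels–Alder reaction of 2,7,9-decatrienals, which has not been shown for a fully substituted diene terminus or for a dienophile carbon beside a quaternary centre. Ring B closes as the cycloaddition ring itself (both new σ-bonds lie in it), and ring A closes through the C5–C10 bond alone, the four-carbon tether C1–C4 completing a six-membered carbocycle in the type 1 mode (tether on the diene terminus). The C5/C10 relationship is set by the diene: with the tether on the Z (inside) position of C10 only the cis-fused transition state is within reach, so C10–CH3 and C5–H end cis. C6 is set relative to C5 by the E-enal, suprafacial addition leaving the formyl group trans to C4 (and endo), that is cis to C5–H. The absolute sense comes from the catalyst: in 18 the benzyl group of the (2R,5R) salt covers the Si face at C6, so the diene adds to the Re face, which corresponds to (1R,4aS,8aR)-20. The step needs periselectivity over the [1,5]-hydrogen shift of the Z-diene and over a stepwise Michael addition ending in proton loss; the low temperature allowed by iminium activation answers the first, while the gem-dimethyl group in the tether and the bias of the diene away from its s-trans form (C8 methyl against the Z substituent on C10) favour the folded, reactive conformer.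

Step 11
Reactants: 20 (1R,4aS,8aR)-4-[2-(tert-butyldiphenylsilyloxy)ethyl]-3,4a,8,8-tetramethyl-1,2,4a,5,6,7,8,8a-octahydronaphthalene-1-carbaldehyde
Product: 21 tert-butyl{2-[(4aR,8aS)-2,5,5,8a-tetramethyl-3,4,4a,5,6,7,8,8a-octahydronaphthalen-1-yl]ethoxy}diphenylsilane
Conditions: RhCl(PPh3)3 (1.1 equiv), toluene, 110 °C
Reagents that add atoms: none
Why: Tsuji–Wilkinson decarbonylation; oxidative addition of the formyl C–H bond to monovalent rhodium, extrusion of CO and C–H reductive elimination replace CHO by H. The C6 centre is erased on purpose, C5 and C10 cannot epimerise, and the tetrasubstituted C8=C9 alkene is too hindered for hydroacylation or migration.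

Step 12
Reactants: 21 tert-butyl{2-[(4aR,8aS)-2,5,5,8a-tetramethyl-3,4,4a,5,6,7,8,8a-octahydronaphthalen-1-yl]ethoxy}diphenylsilane
Product: 22 2-[(4aR,8aS)-2,5,5,8a-tetramethyl-3,4,4a,5,6,7,8,8a-octahydronaphthalen-1-yl]ethan-1-ol
Conditions: Bu4NF, THF, rt
Reagents that add atoms: none
Why: Fluoride-induced desilylation frees the C12 alcohol; nothing else in 21 is sensitive to fluoride or mild base.

Step 13
Reactants: 22 2-[(4aR,8aS)-2,5,5,8a-tetramethyl-3,4,4a,5,6,7,8,8a-octahydronaphthalen-1-yl]ethan-1-ol
Product: 23 (4aR,8aS)-1-(2-bromoethyl)-2,5,5,8a-tetramethyl-3,4,4a,5,6,7,8,8a-octahydronaphthalene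
Conditions: CBr4, PPh3, CH2Cl2, 0 °C
Reagents that add atoms: tetrabromomethane, BrC(Br)(Br)Br
Why: Appel bromination (SN2 displacement of the alkoxyphosphonium ion by bromide) under neutral conditions, which avoids protonation of the tetrasubstituted alkene.

Step 14
Reactants: 24 propargyl alcohol; 25 (E)-(2-bromovinyl)trimethylsilane
Product: 26 (E)-5-(trimethylsilyl)pent-4-en-2-yn-1-ol
Conditions: PdCl2(PPh3)2 (2 mol%), CuI (4 mol%), i-Pr2NH, THF, rt
Reagents that add atoms: none
Why: Sonogashira coupling of the terminal alkyne with the alkenyl bromide goes with retention of the E geometry and tolerates the free hydroxyl group.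

Step 15
Reactants: 23 (4aR,8aS)-1-(2-bromoethyl)-2,5,5,8a-tetramethyl-3,4,4a,5,6,7,8,8a-octahydronaphthalene; 26 (E)-5-(trimethylsilyl)pent-4-en-2-yn-1-ol
Product: 30 (2E,4E)-2-{2-[(4aR,8aS)-2,5,5,8a-tetramethyl-3,4,4a,5,6,7,8,8a-octahydronaphthalen-1-yl]ethyl}-5-(trimethylsilyl)penta-2,4-dien-1-ol, via Grignard reagent 27 (not isolated), via bromomagnesium enynolate 28 (not isolated), via alkenylmagnesium chelate 29 (not isolated)
Conditions: 23, Mg, Et2O, reflux; separately 26 (1.5 equiv), EtMgBr (1.5 equiv), Et2O, −20 °C; combine, CuI (10 mol%), Et2O/toluene, −10 °C → rt; aq. NH4Cl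
Reagents that add atoms: none
Why: Copper-catalysed anti-carbomagnesiation of a propargylic alkoxide (Duboudin–Jousseaume type): the alkyl group of 27 goes to the alkyne carbon next to the CH2O group (C13) and magnesium to C14 on the opposite side, held in chelate 29, so that after protonation C12 is cis to C15 and CH2OH trans to it (2E). Pre-forming 28 with EtMgBr spares the valuable Grignard reagent, and the vinylsilane is inert to Grignard and organocopper species.

Step 16
Reactants: 30 (2E,4E)-2-{2-[(4aR,8aS)-2,5,5,8a-tetramethyl-3,4,4a,5,6,7,8,8a-octahydronaphthalen-1-yl]ethyl}-5-(trimethylsilyl)penta-2,4-dien-1-ol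
Product: 31 (2E,4E)-5-iodo-2-{2-[(4aR,8aS)-2,5,5,8a-tetramethyl-3,4,4a,5,6,7,8,8a-octahydronaphthalen-1-yl]ethyl}penta-2,4-dien-1-ol
Conditions: NIS (1.05 equiv), 2,6-lutidine, (CF3)2CHOH, 0 °C
Reagents that add atoms: N-iodosuccinimide, O=C1CCC(=O)N1I
Why: Electrophilic ipso-iododesilylation; attack at the silicon-bearing C16 gives a β-silyl-stabilised cation that loses the silyl group with retention of the E geometry. The terminal dienylsilane is the most accessible nucleophilic π-site, and the buffered, stoichiometric reagent at 0 °C is meant to spare the hindered C8=C9 alkene.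

Step 17
Reactants: 32 4-bromofuran-2(5H)-one
Product: 33 4-(tributylstannyl)furan-2(5H)-one
Conditions: (Bu3Sn)2, Pd(PPh3)4 (5 mol%), THF, 65 °C
Reagents that add atoms: hexabutyldistannane, CCCC[Sn](CCCC)(CCCC)[Sn](CCCC)(CCCC)CCCC
Why: Palladium-catalysed stannylation of the alkenyl bromide with the distannane (oxidative addition, Sn–Sn transmetalation, reductive elimination) gives the known stannylbutenolide under neutral conditions.

Step 18
Reactants: 31 (2E,4E)-5-iodo-2-{2-[(4aR,8aS)-2,5,5,8a-tetramethyl-3,4,4a,5,6,7,8,8a-octahydronaphthalen-1-yl]ethyl}penta-2,4-dien-1-ol; 33 4-(tributylstannyl)furan-2(5H)-one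
Product: 34 4-[(1E,3E)-4-(hydroxymethyl)-6-[(4aR,8aS)-2,5,5,8a-tetramethyl-3,4,4a,5,6,7,8,8a-octahydronaphthalen-1-yl]hexa-1,3-dien-1-yl]furan-2(5H)-one
Conditions: Pd2(dba)3 (5 mol%), AsPh3, CuI (20 mol%), DMF, rt, dark
Reagents that add atoms: none
Why: Stille coupling; oxidative addition of the dienyl iodide to zerovalent palladium, copper-assisted transmetalation from tin and reductive elimination form C16–C17 with retention of both alkene geometries. The base-free, room-temperature conditions suit the butenolide and the free allylic alcohol.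

## Compound list

1 | isobutyronitrile | CC(C)C#N | starting material
2 | allyl bromide | C=CCBr | starting material
3 | lithiated isobutyronitrile (N-lithio ketene-iminate, formed in situ) | CC(C)=C=N[Li] | intermediate
4 | 2,2-dimethylpent-4-enenitrile | C=CCC(C)(C)C#N | intermediate
5 | 2-acetylbutyrolactone (3-acetyloxolan-2-one, racemic) | CC(=O)C1CCOC1=O | starting material
6 | sodium (1Z)-1-(2-oxooxolan-3-ylidene)ethanolate (chelated enolate, formed in situ) | C/C([O-])=C1\CCOC1=O.[Na+] | intermediate
7 | (1Z)-1-(2-oxooxolan-3-ylidene)ethyl trifluoromethanesulfonate | C/C(OS(=O)(=O)C(F)(F)F)=C1\CCOC1=O | intermediate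
8 | 5-(9-borabicyclo[3.3.1]nonan-9-yl)-2,2-dimethylpentanenitrile (formed in situ) | N#CC(C)(C)CCCB1C2CCCC1CCC2 | intermediate
9 | 2,2-dimethyl-6-[(3Z)-2-oxooxolan-3-ylidene]heptanenitrile | C/C(CCCC(C)(C)C#N)=C1\CCOC1=O | intermediate
10 | (2Z)-7-cyano-2-(2-hydroxyethyl)-N-methoxy-N,3,7-trimethyloct-2-enamide | C/C(CCCC(C)(C)C#N)=C(\CCO)C(=O)N(C)OC | intermediate
11 | (2Z)-2-[2-(tert-butyldiphenylsilyloxy)ethyl]-7-cyano-N-methoxy-N,3,7-trimethyloct-2-enamide | C/C(CCCC(C)(C)C#N)=C(\CCO[Si](c1ccccc1)(c1ccccc1)C(C)(C)C)C(=O)N(C)OC | intermediate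
12 | bromomagnesium hemiaminal adduct of 11 with MeMgBr (tetrahedral chelate, formed in situ) | C/C(CCCC(C)(C)C#N)=C(\CCO[Si](c1ccccc1)(c1ccccc1)C(C)(C)C)C(C)(O[Mg]Br)N(C)OC | intermediate
13 | (6Z)-7-acetyl-9-(tert-butyldiphenylsilyloxy)-2,2,6-trimethylnon-6-enenitrile | C/C(CCCC(C)(C)C#N)=C(\CCO[Si](c1ccccc1)(c1ccccc1)C(C)(C)C)C(C)=O | intermediate
14 | (6Z)-7-[2-(tert-butyldiphenylsilyloxy)ethyl]-2,2,6,8-tetramethylnona-6,8-dienenitrile | C/C(CCCC(C)(C)C#N)=C(\CCO[Si](c1ccccc1)(c1ccccc1)C(C)(C)C)C(C)=C | intermediate
15 | N-(diisobutylaluminio)aldimine of 16 (formed in situ) | C/C(CCCC(C)(C)C=N[Al](CC(C)C)CC(C)C)=C(\CCO[Si](c1ccccc1)(c1ccccc1)C(C)(C)C)C(C)=C | intermediate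
16 | (6Z)-7-[2-(tert-butyldiphenylsilyloxy)ethyl]-2,2,6,8-tetramethylnona-6,8-dienal | C/C(CCCC(C)(C)C=O)=C(\CCO[Si](c1ccccc1)(c1ccccc1)C(C)(C)C)C(C)=C | intermediate
17 | (2E,8Z)-9-[2-(tert-butyldiphenylsilyloxy)ethyl]-4,4,8,10-tetramethylundeca-2,8,10-trienal | O=C/C=C/C(C)(C)CCC/C(C)=C(/CCO[Si](c1ccccc1)(c1ccccc1)C(C)(C)C)C(C)=C | intermediate
18 | E-iminium trifluoroacetate of 17 with (2R,5R)-5-benzyl-2-tert-butyl-3-methylimidazolidin-4-one (formed in situ) | O=C1N(C)[C@H](C(C)(C)C)/[N+](=C/C=C/C(C)(C)CCC/C(C)=C(/CCO[Si](c2ccccc2)(c2ccccc2)C(C)(C)C)C(C)=C)[C@@H]1Cc1ccccc1.[O-]C(=O)C(F)(F)F | intermediate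
19 | iminium trifluoroacetate of 20 with the same imidazolidinone (formed in situ) | CC1=C(CCO[Si](c3ccccc3)(c3ccccc3)C(C)(C)C)[C@@]2(C)CCCC(C)(C)[C@H]2[C@H](/C=[N+]4/[C@@H](C(C)(C)C)N(C)C(=O)[C@H]4Cc4ccccc4)C1.[O-]C(=O)C(F)(F)F | intermediate
20 | (1R,4aS,8aR)-4-[2-(tert-butyldiphenylsilyloxy)ethyl]-3,4a,8,8-tetramethyl-1,2,4a,5,6,7,8,8a-octahydronaphthalene-1-carbaldehyde | CC1=C(CCO[Si](c3ccccc3)(c3ccccc3)C(C)(C)C)[C@@]2(C)CCCC(C)(C)[C@H]2[C@H](C=O)C1 | intermediate
21 | tert-butyl{2-[(4aR,8aS)-2,5,5,8a-tetramethyl-3,4,4a,5,6,7,8,8a-octahydronaphthalen-1-yl]ethoxy}diphenylsilane | CC1=C(CCO[Si](c3ccccc3)(c3ccccc3)C(C)(C)C)[C@@]2(C)CCCC(C)(C)[C@H]2CC1 | intermediate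
22 | 2-[(4aR,8aS)-2,5,5,8a-tetramethyl-3,4,4a,5,6,7,8,8a-octahydronaphthalen-1-yl]ethan-1-ol | CC1=C(CCO)[C@@]2(C)CCCC(C)(C)[C@H]2CC1 | intermediate
23 | (4aR,8aS)-1-(2-bromoethyl)-2,5,5,8a-tetramethyl-3,4,4a,5,6,7,8,8a-octahydronaphthalene | CC1=C(CCBr)[C@@]2(C)CCCC(C)(C)[C@H]2CC1 | intermediate
24 | propargyl alcohol | C#CCO | starting material
25 | (E)-(2-bromovinyl)trimethylsilane | C[Si](C)(C)/C=C/Br | starting material
26 | (E)-5-(trimethylsilyl)pent-4-en-2-yn-1-ol | OCC#C/C=C/[Si](C)(C)C | intermediate
27 | {2-[(4aR,8aS)-2,5,5,8a-tetramethyl-3,4,4a,5,6,7,8,8a-octahydronaphthalen-1-yl]ethyl}magnesium bromide (formed in situ) | CC1=C(CC[Mg]Br)[C@@]2(C)CCCC(C)(C)[C@H]2CC1 | intermediate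
28 | bromomagnesium (E)-5-(trimethylsilyl)pent-4-en-2-yn-1-olate (formed in situ) | Br[Mg]OCC#C/C=C/[Si](C)(C)C | intermediate
29 | C14-magnesiated bromomagnesium alkoxide of 30 (chelated alkenylmagnesium, Mg cis to CH2O, formed in situ) | CC1=C(CC/C(CO[Mg]Br)=C(/[Mg]Br)\C=C\[Si](C)(C)C)[C@@]2(C)CCCC(C)(C)[C@H]2CC1 | intermediate
30 | (2E,4E)-2-{2-[(4aR,8aS)-2,5,5,8a-tetramethyl-3,4,4a,5,6,7,8,8a-octahydronaphthalen-1-yl]ethyl}-5-(trimethylsilyl)penta-2,4-dien-1-ol | CC1=C(CC/C(CO)=C\C=C\[Si](C)(C)C)[C@@]2(C)CCCC(C)(C)[C@H]2CC1 | intermediate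
31 | (2E,4E)-5-iodo-2-{2-[(4aR,8aS)-2,5,5,8a-tetramethyl-3,4,4a,5,6,7,8,8a-octahydronaphthalen-1-yl]ethyl}penta-2,4-dien-1-ol | CC1=C(CC/C(CO)=C\C=C\I)[C@@]2(C)CCCC(C)(C)[C@H]2CC1 | intermediate
32 | 4-bromofuran-2(5H)-one | O=C1C=C(Br)CO1 | starting material
33 | 4-(tributylstannyl)furan-2(5H)-one | CCCC[Sn](CCCC)(CCCC)C1=CC(=O)OC1 | intermediate
34 | 4-[(1E,3E)-4-(hydroxymethyl)-6-[(4aR,8aS)-2,5,5,8a-tetramethyl-3,4,4a,5,6,7,8,8a-octahydronaphthalen-1-yl]hexa-1,3-dien-1-yl]furan-2(5H)-one | CC1=C(CC/C(=C\C=C\C2=CC(=O)OC2)CO)[C@@]2(C)CCCC(C)(C)[C@H]2CC1 | target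

## Step count and weak points

Total: 18 steps. Longest linear sequence: 15 steps (steps 1, 3–13, 15, 16 and 18). Steps 2, 14 and 17 prepare side fragments.

**Step 10 (key step, new method).** The cycloaddition may not proceed at temperatures where the iminium pathway dominates, because the C5–C10 bond joins a neopentyl carbon to a centre that becomes quaternary. Turnover may also stall through slow hydrolysis of the hindered product iminium, or the reaction may stop after the first bond and end in proton loss. If forced by warming, an uncatalysed background reaction would erode the enantiomeric purity.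

Fallback from known chemistry, setting out from aldehyde 16 and returning at 20:
- Masamune–Roush olefination of 16 (LiCl, i-Pr2NEt, MeCN) with diethyl {2-[(4R)-4-benzyl-2-oxo-1,3-oxazolidin-3-yl]-2-oxoethyl}phosphonate would give the N-acyloxazolidinone (4R)-4-benzyl-3-[(2E,8Z)-9-[2-(tert-butyldiphenylsilyloxy)ethyl]-4,4,8,10-tetramethylundeca-2,8,10-trienoyl]-1,3-oxazolidin-2-one F1.
- Me2AlCl (1.4 equiv) in CH2Cl2 at −30 °C should induce the auxiliary-controlled intramolecular Diels–Alder reaction through the chelated s-cis dienophile. The Z-diene again allows only the cis fusion, and the (4R)-benzyl group is predicted to leave the required face open. The product is the cycloadduct imide F2.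
- LiBH4 in wet Et2O would cleave the auxiliary reductively to the C6 hydroxymethyl compound F3.
- Dess–Martin oxidation would give 20.

**Step 15.** Carbometalation may lose regio- or stereocontrol on the conjugated enynol (syn addition, or addition across the enyne), and Wurtz-type homocoupling during Grignard formation would consume the limiting fragment.

Fallback from 23, returning at 30:
- Alkylation of the sodium salt of triethyl phosphonoacetate with 23 (NaH, DMF, 60 °C) would give ethyl 2-(diethoxyphosphoryl)-4-[(4aR,8aS)-2,5,5,8a-tetramethyl-3,4,4a,5,6,7,8,8a-octahydronaphthalen-1-yl]butanoate F4.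
- Horner–Wadsworth–Emmons reaction of F4 with (E)-3-(trimethylsilyl)prop-2-enal (NaH, THF) should give mainly the E-configured dienoate F5, with the ester trans to C15.
- i-Bu2AlH reduction would give 30.

**Step 16.** Iodonium formation at the electron-rich tetrasubstituted C8=C9 alkene, followed by capture by the C13 hydroxymethyl oxygen, may compete with ipso attack at silicon. Reversible iodonium addition to the diene could also erode the E geometry.

Fallback from 23, returning directly at 34:
- Sonogashira coupling of 24 with (E)-tributyl(2-iodovinyl)stannane would give (E)-5-(tributylstannyl)pent-4-en-2-yn-1-ol F6.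
- Carbomagnesiation of F6 with 27, as in step 15, would give the dienylstannane F7.
- Stille coupling of F7 with bromide 32 would reach 34 with no electrophilic iodination.

**Step 11.** Oxidative addition at the hindered secondary formyl group may be slow, and at the temperature then needed β-hydride elimination from the alkylrhodium intermediate would divert material to alkenes.

Fallback from 20, returning at 21:
- Pinnick oxidation (NaClO2, NaH2PO4, 2-methylbut-2-ene) would give carboxylic acid F8.
- Conversion into the N-hydroxypyridine-2-thione ester F9 and photolysis with t-BuSH (Barton reductive decarboxylation) would give 21.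

**Step 7.** γ-Deprotonation of the twisted enone by the ylide may scramble the C9=C10 geometry or deconjugate the ketone before the hindered carbonyl is methylenated.

Fallback from 9, returning at 14:
- Excess MeMgBr would open the lactone to the tertiary alcohol diol F10.
- Selective silylation of the primary hydroxyl would give F11.
- Burgess dehydration, which can only remove a methyl hydrogen, would give diene 14 without a ketone ever being exposed to base.

## Further compounds

F1 | step 10 | (4R)-4-benzyl-3-[(2E,8Z)-9-[2-(tert-butyldiphenylsilyloxy)ethyl]-4,4,8,10-tetramethylundeca-2,8,10-trienoyl]-1,3-oxazolidin-2-one | O=C(/C=C/C(C)(C)CCC/C(C)=C(/CCO[Si](c1ccccc1)(c1ccccc1)C(C)(C)C)C(C)=C)N1[C@H](Cc2ccccc2)COC1=O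
F2 | step 10 | (4R)-4-benzyl-3-{[(1R,4aS,8aR)-4-[2-(tert-butyldiphenylsilyloxy)ethyl]-3,4a,8,8-tetramethyl-1,2,4a,5,6,7,8,8a-octahydronaphthalen-1-yl]carbonyl}-1,3-oxazolidin-2-one | CC1=C(CCO[Si](c3ccccc3)(c3ccccc3)C(C)(C)C)[C@@]2(C)CCCC(C)(C)[C@H]2[C@H](C(=O)N4[C@H](Cc5ccccc5)COC4=O)C1
F3 | step 10 | [(1R,4aS,8aR)-4-[2-(tert-butyldiphenylsilyloxy)ethyl]-3,4a,8,8-tetramethyl-1,2,4a,5,6,7,8,8a-octahydronaphthalen-1-yl]methanol | CC1=C(CCO[Si](c3ccccc3)(c3ccccc3)C(C)(C)C)[C@@]2(C)CCCC(C)(C)[C@H]2[C@H](CO)C1
F4 | step 15 | ethyl 2-(diethoxyphosphoryl)-4-[(4aR,8aS)-2,5,5,8a-tetramethyl-3,4,4a,5,6,7,8,8a-octahydronaphthalen-1-yl]butanoate (both epimers at C2) | CC1=C(CCC(C(=O)OCC)P(=O)(OCC)OCC)[C@@]2(C)CCCC(C)(C)[C@H]2CC1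
F5 | step 15 | ethyl (2E,4E)-2-{2-[(4aR,8aS)-2,5,5,8a-tetramethyl-3,4,4a,5,6,7,8,8a-octahydronaphthalen-1-yl]ethyl}-5-(trimethylsilyl)penta-2,4-dienoate | CC1=C(CC/C(C(=O)OCC)=C\C=C\[Si](C)(C)C)[C@@]2(C)CCCC(C)(C)[C@H]2CC1
F6 | step 16 | (E)-5-(tributylstannyl)pent-4-en-2-yn-1-ol | OCC#C/C=C/[Sn](CCCC)(CCCC)CCCC
F7 | step 16 | (2E,4E)-2-{2-[(4aR,8aS)-2,5,5,8a-tetramethyl-3,4,4a,5,6,7,8,8a-octahydronaphthalen-1-yl]ethyl}-5-(tributylstannyl)penta-2,4-dien-1-ol | CC1=C(CC/C(CO)=C\C=C\[Sn](CCCC)(CCCC)CCCC)[C@@]2(C)CCCC(C)(C)[C@H]2CC1
F8 | step 11 | (1R,4aS,8aR)-4-[2-(tert-butyldiphenylsilyloxy)ethyl]-3,4a,8,8-tetramethyl-1,2,4a,5,6,7,8,8a-octahydronaphthalene-1-carboxylic acid | CC1=C(CCO[Si](c3ccccc3)(c3ccccc3)C(C)(C)C)[C@@]2(C)CCCC(C)(C)[C@H]2[C@H](C(=O)O)C1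
F9 | step 11 | 2-thioxopyridin-1(2H)-yl (1R,4aS,8aR)-4-[2-(tert-butyldiphenylsilyloxy)ethyl]-3,4a,8,8-tetramethyl-1,2,4a,5,6,7,8,8a-octahydronaphthalene-1-carboxylate | CC1=C(CCO[Si](c3ccccc3)(c3ccccc3)C(C)(C)C)[C@@]2(C)CCCC(C)(C)[C@H]2[C@H](C(=O)ON4C=CC=CC4=S)C1
F10 | step 7 | (6Z)-8-hydroxy-7-(2-hydroxyethyl)-2,2,6,8-tetramethylnon-6-enenitrile | C/C(CCCC(C)(C)C#N)=C(\CCO)C(C)(C)O
F11 | step 7 | (6Z)-7-[2-(tert-butyldiphenylsilyloxy)ethyl]-8-hydroxy-2,2,6,8-tetramethylnon-6-enenitrile | C/C(CCCC(C)(C)C#N)=C(\CCO[Si](c1ccccc1)(c1ccccc1)C(C)(C)C)C(C)(C)O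
A1 | alternative 1 | tert-butyl 2-[(4aR,8aS)-2,5,5,8a-tetramethyl-3-oxo-3,4,4a,5,6,7,8,8a-octahydronaphthalen-1-yl]acetate | CC1=C(CC(=O)OC(C)(C)C)[C@@]2(C)CCCC(C)(C)[C@H]2CC1=O
A2 | alternative 1 | tert-butyl 2-[(6S)-2,6-dimethyl-6-(4-methylpent-4-en-1-yl)-3-oxocyclohexa-1,4-dien-1-yl]acetate | CC1=C(CC(=O)OC(C)(C)C)[C@@](C)(CCCC(C)=C)C=CC1=O
A3 | alternative 2 | 4-{(3E)-4-[(tert-butyldimethylsilyloxy)methyl]-6-[(4aR,8aS)-2,5,5,8a-tetramethyl-3,4,4a,5,6,7,8,8a-octahydronaphthalen-1-yl]hex-3-en-1-yn-1-yl}furan-2(5H)-one | CC1=C(CC/C(=C\C#CC2=CC(=O)OC2)CO[Si](C)(C)C(C)(C)C)[C@@]2(C)CCCC(C)(C)[C@H]2CC1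
A4 | alternative 2 | tert-butyl{[(2E)-2-{2-[(4aR,8aS)-2,5,5,8a-tetramethyl-3,4,4a,5,6,7,8,8a-octahydronaphthalen-1-yl]ethyl}pent-2-en-4-yn-1-yl]oxy}dimethylsilane | CC1=C(CC/C(=C\C#C)CO[Si](C)(C)C(C)(C)C)[C@@]2(C)CCCC(C)(C)[C@H]2CC1
A5 | alternative 2 | ethyl 4-hydroxybut-2-ynoate | CCOC(=O)C#CCO
A6 | alternative 3 | (1R,2S)-2-[4-(tert-butyldimethylsilyloxy)but-1-en-2-yl]-2,6,6-trimethylcyclohex-3-ene-1-carboxylic acid | OC(=O)[C@@H]1C(C)(C)CC=C[C@]1(C)C(=C)CCO[Si](C)(C)C(C)(C)C
A7 | alternative 3 | (6S)-6-[(1E)-5-(tert-butyldimethylsilyloxy)-2-methyl-3-methylidenepent-1-en-1-yl]-4,4-dimethyloxan-2-one | O=C1CC(C)(C)C[C@@H](/C=C(\C)C(=C)CCO[Si](C)(C)C(C)(C)C)O1
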